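Atom numbering used throughout: butenolide O1, C2 (C=O), C3 (Me), C4, C5; exocyclic alkene carbon C6; C7 (Me); cyclopentane C8–C9–C10–C11(Me)–C12; cyclohexene C12–C13–C14=C15(Me)–C16(O-acyl)–C17. The target is compound 30.

## Analysis of the target

The skeleton of 30 is a spiro[4.5]decene in which the fully substituted C12 is shared by a cyclopentane and a cyclohexene; C8 carries the C7 methine that ends in a (Z)-γ-alkylidene α-methylbutenolide, and C16 carries a 3-phenylpropanoate beside the trisubstituted C14=C15 alkene. There are five stereocentres (7S, 8R, 11S, 12S, 16S): the C8 branch and the C11 methyl are trans on the five-membered ring, C13 (the arm leading to the alkene) lies on the side of the C8 branch, the C16 oxygen sits on the face of the six-membered ring that C8 occupies, and C7 is an open-chain centre next to C8. C12 is stereogenic only because the two arms of the six-membered ring differ, so its configuration is decided by which arm receives the alkene and which the oxygen. The sensitive parts are the ylidenebutenolide (electrophilic, isomerised by light and base, and with a C7–H made acidic through the furanolate), the allylic ester, and any C6 aldehyde with its α-centre C7. The difficulty lies in the C7/C8 pair beside a quaternary carbon, in the C11/C12 junction, and in relating the six-ring centres to the five-ring ones across the spiro atom. The plan exploits the 1,4-relationship between C6 and C9: with C6 at the ester oxidation level, C8 is the electrophilic end of an acrylate, and the unfunctionalised ring carbon C9 can be brought in as an aldehyde whose umpoled carbonyl carbon attacks C8 and closes the five-membered ring.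

## Retrosynthetic reasoning

**C5=C6.** The exocyclic alkene is cut last, giving aldehyde 25 and silyloxyfuran 27 (from butenolide 26). This keeps the dienyl lactone out of every earlier step. The forward reaction, a vinylogous aldol addition followed by elimination, has to give the (Z) alkene without disturbing C7.

**C16–O and C16–H.** Aldehyde 25 goes back through alcohol 24 and silyl ether 23 to allylic alcohol 22, and 22 to enone 21. The ester is made by simple acylation, and the C16 centre by a reagent-controlled 1,2-reduction, so that no ring stereocentre has to direct it.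

**C16 oxygen and C15 methyl.** Enone 21 comes from allylic alcohol 20 and this from methylcyclohexene 19 by allylic oxidation. The C15–CH3 bond of 19 is cut to enol triflate 18, which derives (through 17 and 16) from the symmetric 4,4-disubstituted cyclohexanone 15. Enolisation of 15 toward C14 and not C16 is the event that makes C12 a stereocentre; a symmetric six-ring up to this point means that C12 needs no control earlier.

**Functional-group clearance.** Ketone 15 is traced through 14, 13, 12 and 10 to the spiro cyclopentanone 9: the C9 carbonyl is excised, the C6 ester is reduced and protected, and the C15 ketone is unmasked from its ketal.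

**C8–C9 (key disconnection).** Ketone 9 is opened to the 7-oxohept-2-enoate 8. This bond is chosen because its formation closes the cyclopentane and creates C8 and C7 in one catalytic step, next to a quaternary carbon that is already in place. The forward reaction has to add an acyl-anion equivalent to a hindered β-carbon with control of the C8 face and syn delivery of hydrogen to C7.

**C9 oxidation state and C7=C8.** Aldehyde 8 comes from alcohol 7, and 7 from diene ester 5 by anti-Markovnikov hydration of the vinyl group. The (E)-enoate of 5 is cut at C7=C8 to aldehyde 3 and the phosphorus ylide 4, which supplies C6, C7 and the C7 methyl.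

**C11–C12.** Aldehyde 3 is cut between C11 and C12 to the symmetric aldehyde 1 and allylic alcohol 2. The forward reaction makes the quaternary carbon and sets C11, the only stereocentre present before the key step.

## Alternatives that were turned down

Alternative 1: The six-membered ring would be cut at C12–C13 and traced to the open triene A1, in which C12 is the fully substituted end of a cyclopentylidene and C16 carries a silyl enol ether. Heating closes the ring by disrotatory 6π-electrocyclisation to the spiro 2-siloxydiene A2.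
- For: no reagent is needed, and A2 is one hydrolysis away from the C14=C15(Me)–C16 enone. The six-ring pattern that costs the chosen route a desymmetrisation and an allylic oxidation comes for free; on this point the alternative is stronger.
- Against: the C12 configuration is decided by the face of the cyclopentylidene on which C13 bonds, and the face required is the one flanked by the large C8 branch, not the one flanked by the C11 methyl. A fully substituted terminus closes slowly, and at the temperature needed the cis-triene has an open [1,7]-hydrogen shift from C8–H or C11–H that would erase the centres meant to steer the closure. The tetrasubstituted enol ether must also be formed with C14 and C17 cis, and the cyclopentane with C7, C8 and C11 must be built beforehand by other means.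
- Comparison: the chosen strategy gives up the free enone, but sets C7 and C8 in the ring closure and fixes C12 by a choice of arm that a reagent can influence.

Alternative 2: C11–C12 and the bond from C17 to a one-carbon unit are cut together. The enone A3, a 3-substituted cyclohex-2-enone whose side chain ends in a terminal alkene, would add that alkene across the enone on irradiation (β-carbon C12 to C11, α-carbon C17 to the terminal CH2) and give the tricyclic cyclobutyl ketone A4. Later cleavage of the C17–CH2 bond would reveal the C11 methyl.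
- For: one step makes the quaternary carbon, the cyclopentane and C11, and five-membered ring formation first is a dependable rule for three-atom tethers. The C16 ketone is in place and the two arms are distinct from the start, so α-methylation at C15 and dehydrogenation lead straight to the enone; here the alternative is clearly stronger than the chosen route.
- Against: C11 and C12 are controlled only by the single tether centre C8. The cyclobutane must then be opened at one specific bond by electron transfer, which generates an unstabilised primary radical or carbanion and competes with plain reduction of the ketone. C7 and C8 need separate acyclic stereocontrol in making A3, and the key step is photochemical.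
- Comparison: the chosen route breaks no bond that it has made, needs no irradiation, and obtains C7 and C8 from the ring closure itself.

Alternative 3: C8–C12 is cut and traced to the cyclobutanol A5, in which C11 is the carbinol carbon attached to the β-carbon C12 of a cyclohexenone. Iminium activation by a chiral primary amine makes C12 electrophilic, C8 migrates from C11 to C12 with retention, the four-membered ring expands, and the spiro dione A6 results.
- For: this ring expansion of vinylogous α-ketols is an established catalytic asymmetric reaction, so its precedent is better than that of the chosen key step. The substituted ring carbon is the one that migrates, and the C16 ketone is again in place.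
- Against: A6 has a ketone at C11 where the target has a methyl-bearing stereocentre. Turning it into that centre means olefinating a neopentyl ketone and reducing the alkene with the right facial sense under remote control. Two ketones must be told apart, the catalyst has to override the C8 centre, and A5 requires a 2-substituted cyclobutanone with C7 and C8 set.
- Comparison: the chosen route sets C11 first and never touches it again; the price is the later desymmetrisation of the six-membered ring.

Key step: step 5

Assumption: for two of the three chiral reagents whose sense of induction on these substrates cannot be fixed on paper (the phosphoramidite in step 1, the lithium amide in step 11), the antipode named is the one expected from simpler substrates of the same class; if a trial shows the opposite sense, the mirror-image reagent is taken and nothing else changes. For the third, the triazolium salt in step 5, whichever antipode gives ketone 9 in a trial is meant.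

## Route

Step 1
Reactants: 1 1,4-dioxaspiro[4.5]decane-8-carbaldehyde; 2 but-3-en-2-ol (racemic, 3 equiv)
Product: 3 8-[(2S)-but-3-en-2-yl]-1,4-dioxaspiro[4.5]decane-8-carbaldehyde
Conditions: [Ir(cod)Cl]2 (3 mol%), (R)-binaphthyl dibenzazepinyl phosphoramidite (12 mol%), Ph2CHNH2 (20 mol%), Cl3CCO2H (50 mol%), ClCH2CH2Cl, 25 °C
Reagents that add atoms: none
Why: Iridium/enamine dual-catalytic α-allylation of an α-branched aldehyde with a racemic branched allylic alcohol: the amine turns 1 into its symmetric enamine, the acid-activated iridium–phosphoramidite complex ionises 2 with loss of water to a methyl-substituted π-allyl complex, and attack at the substituted terminus forms C11–C12; C11 (S) is set by the ligand alone because the new quaternary carbon is not yet stereogenic, and the alcohol is used in excess because alkyl-substituted alcohols ionise more slowly than aryl-substituted ones.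

Step 2
Reactants: 3 8-[(2S)-but-3-en-2-yl]-1,4-dioxaspiro[4.5]decane-8-carbaldehyde; 4 ethyl 2-(triphenyl-λ5-phosphanylidene)propanoate
Product: 5 ethyl (2E)-3-{8-[(2S)-but-3-en-2-yl]-1,4-dioxaspiro[4.5]decan-8-yl}-2-methylprop-2-enoate
Conditions: toluene, 110 °C, sealed tube
Reagents that add atoms: none
Why: Wittig olefination with a stabilised α-methyl ylide; the aldehyde is neopentylic and has no α-hydrogen, hence the forcing temperature, and the reversible addition of the stabilised ylide leads to the (E)-trisubstituted enoate (C12 trans to CO2Et) that the key step needs.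

Step 3
Reactants: 5 ethyl (2E)-3-{8-[(2S)-but-3-en-2-yl]-1,4-dioxaspiro[4.5]decan-8-yl}-2-methylprop-2-enoate
Product: 7 ethyl (2E)-3-{8-[(2S)-4-hydroxybutan-2-yl]-1,4-dioxaspiro[4.5]decan-8-yl}-2-methylprop-2-enoate, via alkylborane 6 (not isolated)
Conditions: 9-BBN, THF, 0 °C → rt; NaBO3·4H2O, H2O, rt
Reagents that add atoms: 9-borabicyclo[3.3.1]nonane, B1C2CCCC1CCC2 (its boron is found in 6 only); sodium perborate, [Na+].[O-]OB=O (source of the hydroxyl oxygen)
Why: Hydroboration–oxidation: 9-BBN adds only to the monosubstituted alkene, with boron on the terminal carbon C9, and leaves the hindered, electron-poor trisubstituted enoate; perborate oxidises the C–B bond without harming ester or ketal.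

Step 4
Reactants: 7 ethyl (2E)-3-{8-[(2S)-4-hydroxybutan-2-yl]-1,4-dioxaspiro[4.5]decan-8-yl}-2-methylprop-2-enoate
Product: 8 ethyl (2E)-2-methyl-3-{8-[(2S)-4-oxobutan-2-yl]-1,4-dioxaspiro[4.5]decan-8-yl}prop-2-enoate
Conditions: Dess–Martin periodinane, NaHCO3, CH2Cl2, 0 °C → rt
Reagents that add atoms: none
Why: Dess–Martin oxidation of a primary alcohol under buffered conditions; C11 is β to the new carbonyl and cannot epimerise.

Step 5
Reactants: 8 ethyl (2E)-2-methyl-3-{8-[(2S)-4-oxobutan-2-yl]-1,4-dioxaspiro[4.5]decan-8-yl}prop-2-enoate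
Product: 9 ethyl (2S)-2-[(9R,12S)-12-methyl-10-oxo-1,4-dioxadispiro[4.2.4.2]tetradecan-9-yl]propanoate
Conditions: cis-2-(pentafluorophenyl)-5a,10b-dihydro-4H,6H-indeno[2,1-b][1,2,4]triazolo[4,3-d][1,4]oxazin-2-ium tetrafluoroborate (20 mol%, the enantiomer that gives 9), KN(SiMe3)2 (18 mol%), toluene, 23 °C (carbene preformed, volatile amine removed in vacuo)
Reagents that add atoms: none
Why: Proposed new method: the triazolylidene adds to the C9 aldehyde and proton transfer gives the nucleophilic hydroxy-enamine (the acyl-anion equivalent), which attacks C8 of the enoate in a 5-exo-trig closure of the ring C9–C10–C11–C12–C8; the ester enolate so formed is protonated at C7 and the carbene is then expelled from C9 to release the ketone. The closest known reaction type is the carbene-catalysed asymmetric intramolecular Stetter reaction of aliphatic aldehydes with β-substituted and α,β-disubstituted acrylates, which gives cyclopentanones with catalyst-controlled configuration and syn delivery of hydrogen but has not been shown with a fully substituted carbon directly attached to the β-carbon. C8 (R) is set by the catalyst, whose fused indane wall leaves one face of the hydroxy-enamine open so that the branch ends trans to the C11 methyl; the substrate's own bias from C11, relayed across the quaternary carbon, should be small and is what the catalyst has to override. C7 (S) follows from the alkene geometry: the hydroxyl of the adduct hands its proton to the enolate carbon on the face on which the C8–C9 bond was made, and syn addition across the (E)-enoate gives the (7S,8R) pair. The step needs conjugate addition to win over aldol and benzoin reactions of the enolisable aldehyde, and the substrate helps: the quaternary C12 with the C11 branch folds the chain (gem-dialkyl effect), the acceptor has no γ-hydrogen and cannot deconjugate, and the ketal carbon is too remote to take part. Base is kept below the amount of azolium salt and the amine by-product is removed so that no external proton shuttle erodes the C7 selectivity or epimerises C8 of the product.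

Step 6
Reactants: 9 ethyl (2S)-2-[(9R,12S)-12-methyl-10-oxo-1,4-dioxadispiro[4.2.4.2]tetradecan-9-yl]propanoate
Product: 10 ethyl (2S)-2-[(9R,12S)-12-methyl-10-{2-[(4-methylphenyl)sulfonyl]hydrazinylidene}-1,4-dioxadispiro[4.2.4.2]tetradecan-9-yl]propanoate
Conditions: TsNHNH2, EtOH, 50 °C
Reagents that add atoms: 4-methylbenzenesulfonohydrazide, Cc1ccc(cc1)S(=O)(=O)NN
Why: Condensation of the cyclopentanone with tosylhydrazide under neutral conditions; the sulfonamide nitrogen is too poor a nucleophile to cyclise onto the γ-ester, and no acid or base is present that could epimerise C8.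

Step 7
Reactants: 10 ethyl (2S)-2-[(9R,12S)-12-methyl-10-{2-[(4-methylphenyl)sulfonyl]hydrazinylidene}-1,4-dioxadispiro[4.2.4.2]tetradecan-9-yl]propanoate
Product: 12 ethyl (2S)-2-[(9R,12S)-12-methyl-1,4-dioxadispiro[4.2.4.2]tetradecan-9-yl]propanoate, via N-boryl tosylhydrazine 11 (not isolated)
Conditions: catecholborane, CHCl3, 0 °C → rt; NaOAc·3H2O, 60 °C
Reagents that add atoms: catecholborane, B1Oc2ccccc2O1 (its boron is found in 11 only; 12 gains hydrogen alone)
Why: Tosylhydrazone reduction: catecholborane hydroborates the C=N bond, acetate then triggers loss of sulfinate and of N2 from the diazene, and C9 is left as CH2; ester and ketal are inert to catecholborane and C8 is never enolised.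

Step 8
Reactants: 12 ethyl (2S)-2-[(9R,12S)-12-methyl-1,4-dioxadispiro[4.2.4.2]tetradecan-9-yl]propanoate
Product: 13 (2S)-2-[(9R,12S)-12-methyl-1,4-dioxadispiro[4.2.4.2]tetradecan-9-yl]propan-1-ol
Conditions: LiAlH4, THF, 0 °C
Reagents that add atoms: none
Why: Hydride reduction of the ester to the primary alcohol; nothing else is reducible, and reduction outpaces enolisation so C7 is kept.

Step 9
Reactants: 13 (2S)-2-[(9R,12S)-12-methyl-1,4-dioxadispiro[4.2.4.2]tetradecan-9-yl]propan-1-ol
Product: 14 tert-butyl{(2S)-2-[(9R,12S)-12-methyl-1,4-dioxadispiro[4.2.4.2]tetradecan-9-yl]propoxy}diphenylsilane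
Conditions: t-BuPh2SiCl, imidazole, DMF, rt
Reagents that add atoms: tert-butyl(chloro)diphenylsilane, CC(C)(C)[Si](Cl)(c1ccccc1)c1ccccc1
Why: Silylation of the primary alcohol; the tert-butyldiphenylsilyl ether is chosen because it survives the acidic ketal hydrolysis and the organometallic steps and is removed at the end by fluoride without harm to the ester.

Step 10
Reactants: 14 tert-butyl{(2S)-2-[(9R,12S)-12-methyl-1,4-dioxadispiro[4.2.4.2]tetradecan-9-yl]propoxy}diphenylsilane
Product: 15 (1R,4S)-1-[(2S)-1-{[tert-butyl(diphenyl)silyl]oxy}propan-2-yl]-4-methylspiro[4.5]decan-8-one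
Conditions: pyridinium 4-toluenesulfonate, acetone/H2O, 60 °C
Reagents that add atoms: water, O
Why: Acid-catalysed hydrolysis of the dioxolane to the C15 ketone; the silyl ether is stable to the pyridinium salt.

Step 11
Reactants: 15 (1R,4S)-1-[(2S)-1-{[tert-butyl(diphenyl)silyl]oxy}propan-2-yl]-4-methylspiro[4.5]decan-8-one
Product: 16 {[(1R,4S,5R)-1-[(2S)-1-{[tert-butyl(diphenyl)silyl]oxy}propan-2-yl]-4-methylspiro[4.5]dec-7-en-8-yl]oxy}(trimethyl)silane
Conditions: (S,S)-bis(1-phenylethyl)amine hydrochloride, n-BuLi (2 equiv), THF, −78 °C; Me3SiCl, then 15, −95 °C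
Reagents that add atoms: chlorotrimethylsilane, C[Si](C)(C)Cl
Why: Deprotonation by a chiral lithium amide with in situ silylation, here selecting between two diastereotopic ring arms: in the favoured chair the bulkier C8 is equatorial and C11 axial, the C11 methyl leans over the axial hydrogen of C16, and the axial hydrogen of C14 is the accessible one, so the substrate bias and the matched amide both lead to the C14=C15 enol ether; this choice of arm fixes C12 as a stereocentre with C13 on the side of the C8 branch.

Step 12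
Reactants: 16 {[(1R,4S,5R)-1-[(2S)-1-{[tert-butyl(diphenyl)silyl]oxy}propan-2-yl]-4-methylspiro[4.5]dec-7-en-8-yl]oxy}(trimethyl)silane
Product: 18 (1R,4S,5R)-1-[(2S)-1-{[tert-butyl(diphenyl)silyl]oxy}propan-2-yl]-4-methylspiro[4.5]dec-7-en-8-yl trifluoromethanesulfonate, via lithium enolate 17 (not isolated)
Conditions: MeLi, THF, 0 °C; PhNTf2, −78 °C → rt
Reagents that add atoms: N-phenylbis(trifluoromethanesulfonimide), O=S(=O)(N(c1ccccc1)S(=O)(=O)C(F)(F)F)C(F)(F)F
Why: Methyllithium cleaves the Si–O bond to give the lithium enolate without proton exchange, so the regiochemistry of 16 is kept, and O-sulfonylation gives the enol triflate.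

Step 13
Reactants: 18 (1R,4S,5R)-1-[(2S)-1-{[tert-butyl(diphenyl)silyl]oxy}propan-2-yl]-4-methylspiro[4.5]dec-7-en-8-yl trifluoromethanesulfonate
Product: 19 tert-butyl{(2S)-2-[(1R,4S,5R)-4,8-dimethylspiro[4.5]dec-7-en-1-yl]propoxy}diphenylsilane
Conditions: MeMgBr, Fe(acac)3 (5 mol%), THF/N-methylpyrrolidone, −30 → 0 °C
Reagents that add atoms: methylmagnesium bromide, C[Mg]Br
Why: Iron-catalysed cross-coupling of an alkenyl triflate with a methyl Grignard reagent; it is fast at low temperature, keeps the position of the alkene and leaves the silyl ether alone.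

Step 14
Reactants: 19 tert-butyl{(2S)-2-[(1R,4S,5R)-4,8-dimethylspiro[4.5]dec-7-en-1-yl]propoxy}diphenylsilane
Product: 20 (1R,4S,5S,7RS)-1-[(2S)-1-{[tert-butyl(diphenyl)silyl]oxy}propan-2-yl]-4,8-dimethylspiro[4.5]dec-8-en-7-ol
Conditions: SeO2 (0.5 equiv), t-BuOOH, CH2Cl2, 0 °C → rt
Reagents that add atoms: selenium dioxide, O=[Se]=O (carries the oxygen); tert-butyl hydroperoxide, CC(C)(C)OO (terminal oxidant)
Why: Allylic oxidation by selenium dioxide (ene reaction, then [2,3]-sigmatropic shift): oxygen goes to the ring CH2 at the more substituted end of the trisubstituted alkene, which is C16, and the double bond returns to C14=C15; the C16 configuration is of no concern because the next step removes it.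

Step 15
Reactants: 20 (1R,4S,5S,7RS)-1-[(2S)-1-{[tert-butyl(diphenyl)silyl]oxy}propan-2-yl]-4,8-dimethylspiro[4.5]dec-8-en-7-ol
Product: 21 (1R,4S,5S)-1-[(2S)-1-{[tert-butyl(diphenyl)silyl]oxy}propan-2-yl]-4,8-dimethylspiro[4.5]dec-8-en-7-one
Conditions: Dess–Martin periodinane, NaHCO3, CH2Cl2, rt
Reagents that add atoms: none
Why: Dess–Martin oxidation of the allylic alcohol to the 2-methylcyclohexenone; any enone already formed in step 14 converges here.

Step 16
Reactants: 21 (1R,4S,5S)-1-[(2S)-1-{[tert-butyl(diphenyl)silyl]oxy}propan-2-yl]-4,8-dimethylspiro[4.5]dec-8-en-7-one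
Product: 22 (1R,4S,5S,7S)-1-[(2S)-1-{[tert-butyl(diphenyl)silyl]oxy}propan-2-yl]-4,8-dimethylspiro[4.5]dec-8-en-7-ol
Conditions: (R)-2-methyl-CBS-oxazaborolidine (0.5 equiv), BH3·SMe2, THF, −40 °C
Reagents that add atoms: none
Why: CBS reduction: 1,2-reduction of the enone under reagent control; with the alkenyl carbon as the large group, the (R)-oxazaborolidine delivers hydride to the face that gives the (16S) alcohol, oxygen on the ring face of C8.

Step 17
Reactants: 22 (1R,4S,5S,7S)-1-[(2S)-1-{[tert-butyl(diphenyl)silyl]oxy}propan-2-yl]-4,8-dimethylspiro[4.5]dec-8-en-7-ol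
Product: 23 (1R,4S,5S,7S)-1-[(2S)-1-{[tert-butyl(diphenyl)silyl]oxy}propan-2-yl]-4,8-dimethylspiro[4.5]dec-8-en-7-yl 3-phenylpropanoate
Conditions: 3-phenylpropanoyl chloride, pyridine, 4-(dimethylamino)pyridine (cat.), CH2Cl2, 0 °C → rt
Reagents that add atoms: 3-phenylpropanoyl chloride, O=C(Cl)CCc1ccccc1
Why: Acylation of the secondary allylic alcohol with the acid chloride under nucleophilic catalysis; the C16–O bond is not broken, so the configuration is retained.

Step 18
Reactants: 23 (1R,4S,5S,7S)-1-[(2S)-1-{[tert-butyl(diphenyl)silyl]oxy}propan-2-yl]-4,8-dimethylspiro[4.5]dec-8-en-7-yl 3-phenylpropanoate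
Product: 24 (1R,4S,5S,7S)-1-[(2S)-1-hydroxypropan-2-yl]-4,8-dimethylspiro[4.5]dec-8-en-7-yl 3-phenylpropanoate
Conditions: HF·pyridine, pyridine, THF, 0 °C → rt
Reagents that add atoms: none
Why: Fluoride cleavage of the primary silyl ether; the buffered reagent neither ionises the allylic ester nor moves the alkene.

Step 19
Reactants: 24 (1R,4S,5S,7S)-1-[(2S)-1-hydroxypropan-2-yl]-4,8-dimethylspiro[4.5]dec-8-en-7-yl 3-phenylpropanoate
Product: 25 (1R,4S,5S,7S)-4,8-dimethyl-1-[(2S)-1-oxopropan-2-yl]spiro[4.5]dec-8-en-7-yl 3-phenylpropanoate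
Conditions: Dess–Martin periodinane, NaHCO3, CH2Cl2, 0 °C
Reagents that add atoms: none
Why: Dess–Martin oxidation to the α-branched aldehyde under buffered conditions; the aldehyde is used at once so that C7 is not put at risk.

Step 20
Reactants: 26 3-methylfuran-2(5H)-one
Product: 27 tert-butyl(dimethyl)[(3-methylfuran-2-yl)oxy]silane
Conditions: t-BuMe2SiOTf, Et3N, CH2Cl2, 0 °C
Reagents that add atoms: tert-butyldimethylsilyl trifluoromethanesulfonate, CC(C)(C)[Si](C)(C)OS(=O)(=O)C(F)(F)F
Why: Soft enolisation and O-silylation of the butenolide, which gives the aromatic 2-silyloxyfuran.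

Step 21
Reactants: 25 (1R,4S,5S,7S)-4,8-dimethyl-1-[(2S)-1-oxopropan-2-yl]spiro[4.5]dec-8-en-7-yl 3-phenylpropanoate; 27 tert-butyl(dimethyl)[(3-methylfuran-2-yl)oxy]silane
Product: 28 (1R,4S,5S,7S)-1-[(2S)-1-hydroxy-1-(4-methyl-5-oxo-2,5-dihydrofuran-2-yl)propan-2-yl]-4,8-dimethylspiro[4.5]dec-8-en-7-yl 3-phenylpropanoate (mixture at the two new centres)
Conditions: BF3·OEt2, CH2Cl2, −78 °C; aqueous NaHCO3
Reagents that add atoms: none
Why: Vinylogous Mukaiyama aldol reaction: the silyloxyfuran attacks the Lewis-acid-activated aldehyde through its γ-carbon C5 and forms C5–C6 at −78 °C without epimerising C7; the two new centres are removed in the next step, so their configuration does not matter.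

Step 22
Reactants: 28 (1R,4S,5S,7S)-1-[(2S)-1-hydroxy-1-(4-methyl-5-oxo-2,5-dihydrofuran-2-yl)propan-2-yl]-4,8-dimethylspiro[4.5]dec-8-en-7-yl 3-phenylpropanoate
Product: 30 (1R,4S,5S,7S)-4,8-dimethyl-1-{(2S)-1-[(2Z)-4-methyl-5-oxofuran-2(5H)-ylidene]propan-2-yl}spiro[4.5]dec-8-en-7-yl 3-phenylpropanoate, via mesylate 29 (not isolated)
Conditions: MeSO2Cl, Et3N, CH2Cl2, −20 °C; 1,8-diazabicyclo[5.4.0]undec-7-ene, −20 → 0 °C
Reagents that add atoms: methanesulfonyl chloride, CS(=O)(=O)Cl (its atoms are found in 29 only)
Why: Mesylation and E1cB elimination through the furanolate give the exocyclic C5=C6 alkene; the (Z) isomer, with C7 turned toward the ring oxygen and away from C4–H, is the less strained one and should prevail, and short exposure to the amidine at low temperature avoids deprotonation at C7.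

## Compound list

1 | 1,4-dioxaspiro[4.5]decane-8-carbaldehyde | O=CC1CCC2(CC1)OCCO2 | starting material
2 | but-3-en-2-ol (racemic) | CC(O)C=C | starting material
3 | 8-[(2S)-but-3-en-2-yl]-1,4-dioxaspiro[4.5]decane-8-carbaldehyde | C=C[C@H](C)C1(C=O)CCC2(CC1)OCCO2 | intermediate
4 | ethyl 2-(triphenyl-λ5-phosphanylidene)propanoate | CCOC(=O)C(C)=P(c1ccccc1)(c1ccccc1)c1ccccc1 | starting material
5 | ethyl (2E)-3-{8-[(2S)-but-3-en-2-yl]-1,4-dioxaspiro[4.5]decan-8-yl}-2-methylprop-2-enoate | CCOC(=O)/C(C)=C/C1(CCC2(CC1)OCCO2)[C@@H](C)C=C | intermediate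
6 | ethyl (2E)-3-{8-[(2S)-4-(9-borabicyclo[3.3.1]nonan-9-yl)butan-2-yl]-1,4-dioxaspiro[4.5]decan-8-yl}-2-methylprop-2-enoate | CCOC(=O)/C(C)=C/C1(CCC2(CC1)OCCO2)[C@@H](C)CCB1C2CCCC1CCC2 | intermediate
7 | ethyl (2E)-3-{8-[(2S)-4-hydroxybutan-2-yl]-1,4-dioxaspiro[4.5]decan-8-yl}-2-methylprop-2-enoate | CCOC(=O)/C(C)=C/C1(CCC2(CC1)OCCO2)[C@@H](C)CCO | intermediate
8 | ethyl (2E)-2-methyl-3-{8-[(2S)-4-oxobutan-2-yl]-1,4-dioxaspiro[4.5]decan-8-yl}prop-2-enoate | O=CC[C@H](C)C1(CCC2(OCCO2)CC1)/C=C(\C)C(=O)OCC | intermediate
9 | ethyl (2S)-2-[(9R,12S)-12-methyl-10-oxo-1,4-dioxadispiro[4.2.4.2]tetradecan-9-yl]propanoate | CCOC(=O)[C@@H](C)[C@H]1C(=O)C[C@H](C)C12CCC3(OCCO3)CC2 | intermediate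
10 | ethyl (2S)-2-[(9R,12S)-12-methyl-10-{2-[(4-methylphenyl)sulfonyl]hydrazinylidene}-1,4-dioxadispiro[4.2.4.2]tetradecan-9-yl]propanoate | CCOC(=O)[C@@H](C)[C@H]1C(=NNS(=O)(=O)c3ccc(C)cc3)C[C@H](C)C12CCC3(OCCO3)CC2 | intermediate
11 | ethyl (2S)-2-[(9R,12S)-10-{1-(1,3,2-benzodioxaborol-2-yl)-2-[(4-methylphenyl)sulfonyl]hydrazinyl}-12-methyl-1,4-dioxadispiro[4.2.4.2]tetradecan-9-yl]propanoate | CCOC(=O)[C@@H](C)[C@H]1C(N(NS(=O)(=O)c3ccc(C)cc3)B3Oc4ccccc4O3)C[C@H](C)C12CCC3(OCCO3)CC2 | intermediate
12 | ethyl (2S)-2-[(9R,12S)-12-methyl-1,4-dioxadispiro[4.2.4.2]tetradecan-9-yl]propanoate | CCOC(=O)[C@@H](C)[C@H]1CC[C@H](C)C12CCC3(OCCO3)CC2 | intermediate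
13 | (2S)-2-[(9R,12S)-12-methyl-1,4-dioxadispiro[4.2.4.2]tetradecan-9-yl]propan-1-ol | OC[C@@H](C)[C@H]1CC[C@H](C)C12CCC3(OCCO3)CC2 | intermediate
14 | tert-butyl{(2S)-2-[(9R,12S)-12-methyl-1,4-dioxadispiro[4.2.4.2]tetradecan-9-yl]propoxy}diphenylsilane | CC(C)(C)[Si](c1ccccc1)(c1ccccc1)OC[C@@H](C)[C@H]1CC[C@H](C)C12CCC3(OCCO3)CC2 | intermediate
15 | (1R,4S)-1-[(2S)-1-{[tert-butyl(diphenyl)silyl]oxy}propan-2-yl]-4-methylspiro[4.5]decan-8-one | CC(C)(C)[Si](c1ccccc1)(c1ccccc1)OC[C@@H](C)[C@H]1CC[C@H](C)C12CCC(=O)CC2 | intermediate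
16 | {[(1R,4S,5R)-1-[(2S)-1-{[tert-butyl(diphenyl)silyl]oxy}propan-2-yl]-4-methylspiro[4.5]dec-7-en-8-yl]oxy}(trimethyl)silane | CC(C)(C)[Si](c1ccccc1)(c1ccccc1)OC[C@@H](C)[C@H]1CC[C@H](C)[C@@]12CC=C(O[Si](C)(C)C)CC2 | intermediate
17 | lithium (1R,4S,5R)-1-[(2S)-1-{[tert-butyl(diphenyl)silyl]oxy}propan-2-yl]-4-methylspiro[4.5]dec-7-en-8-olate | CC(C)(C)[Si](c1ccccc1)(c1ccccc1)OC[C@@H](C)[C@H]1CC[C@H](C)[C@@]12CC=C([O-])CC2.[Li+] | intermediate
18 | (1R,4S,5R)-1-[(2S)-1-{[tert-butyl(diphenyl)silyl]oxy}propan-2-yl]-4-methylspiro[4.5]dec-7-en-8-yl trifluoromethanesulfonate | CC(C)(C)[Si](c1ccccc1)(c1ccccc1)OC[C@@H](C)[C@H]1CC[C@H](C)[C@@]12CC=C(OS(=O)(=O)C(F)(F)F)CC2 | intermediate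
19 | tert-butyl{(2S)-2-[(1R,4S,5R)-4,8-dimethylspiro[4.5]dec-7-en-1-yl]propoxy}diphenylsilane | CC(C)(C)[Si](c1ccccc1)(c1ccccc1)OC[C@@H](C)[C@H]1CC[C@H](C)[C@@]12CC=C(C)CC2 | intermediate
20 | (1R,4S,5S,7RS)-1-[(2S)-1-{[tert-butyl(diphenyl)silyl]oxy}propan-2-yl]-4,8-dimethylspiro[4.5]dec-8-en-7-ol | CC(C)(C)[Si](c1ccccc1)(c1ccccc1)OC[C@@H](C)[C@H]1CC[C@H](C)[C@@]12CC=C(C)C(O)C2 | intermediate
21 | (1R,4S,5S)-1-[(2S)-1-{[tert-butyl(diphenyl)silyl]oxy}propan-2-yl]-4,8-dimethylspiro[4.5]dec-8-en-7-one | CC(C)(C)[Si](c1ccccc1)(c1ccccc1)OC[C@@H](C)[C@H]1CC[C@H](C)[C@@]12CC=C(C)C(=O)C2 | intermediate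
22 | (1R,4S,5S,7S)-1-[(2S)-1-{[tert-butyl(diphenyl)silyl]oxy}propan-2-yl]-4,8-dimethylspiro[4.5]dec-8-en-7-ol | CC(C)(C)[Si](c1ccccc1)(c1ccccc1)OC[C@@H](C)[C@H]1CC[C@H](C)[C@@]12CC=C(C)[C@@H](O)C2 | intermediate
23 | (1R,4S,5S,7S)-1-[(2S)-1-{[tert-butyl(diphenyl)silyl]oxy}propan-2-yl]-4,8-dimethylspiro[4.5]dec-8-en-7-yl 3-phenylpropanoate | CC(C)(C)[Si](c1ccccc1)(c1ccccc1)OC[C@@H](C)[C@H]1CC[C@H](C)[C@@]12CC=C(C)[C@@H](OC(=O)CCc3ccccc3)C2 | intermediate
24 | (1R,4S,5S,7S)-1-[(2S)-1-hydroxypropan-2-yl]-4,8-dimethylspiro[4.5]dec-8-en-7-yl 3-phenylpropanoate | OC[C@@H](C)[C@H]1CC[C@H](C)[C@@]12CC=C(C)[C@@H](OC(=O)CCc3ccccc3)C2 | intermediate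
25 | (1R,4S,5S,7S)-4,8-dimethyl-1-[(2S)-1-oxopropan-2-yl]spiro[4.5]dec-8-en-7-yl 3-phenylpropanoate | O=C[C@@H](C)[C@H]1CC[C@H](C)[C@@]12CC=C(C)[C@@H](OC(=O)CCc3ccccc3)C2 | intermediate
26 | 3-methylfuran-2(5H)-one | CC1=CCOC1=O | starting material
27 | tert-butyl(dimethyl)[(3-methylfuran-2-yl)oxy]silane | Cc1ccoc1O[Si](C)(C)C(C)(C)C | intermediate
28 | (1R,4S,5S,7S)-1-[(2S)-1-hydroxy-1-(4-methyl-5-oxo-2,5-dihydrofuran-2-yl)propan-2-yl]-4,8-dimethylspiro[4.5]dec-8-en-7-yl 3-phenylpropanoate | CC1=CC(OC1=O)C(O)[C@@H](C)[C@H]2CC[C@H](C)[C@@]23CC=C(C)[C@@H](OC(=O)CCc4ccccc4)C3 | intermediate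
29 | (1R,4S,5S,7S)-4,8-dimethyl-1-[(2S)-1-[(methylsulfonyl)oxy]-1-(4-methyl-5-oxo-2,5-dihydrofuran-2-yl)propan-2-yl]spiro[4.5]dec-8-en-7-yl 3-phenylpropanoate | CC1=CC(OC1=O)C(OS(C)(=O)=O)[C@@H](C)[C@H]2CC[C@H](C)[C@@]23CC=C(C)[C@@H](OC(=O)CCc4ccccc4)C3 | intermediate
30 | (1R,4S,5S,7S)-4,8-dimethyl-1-{(2S)-1-[(2Z)-4-methyl-5-oxofuran-2(5H)-ylidene]propan-2-yl}spiro[4.5]dec-8-en-7-yl 3-phenylpropanoate (CNP0260277.1) | CC1=C/C(=C/[C@@H](C)[C@H]2CC[C@H](C)[C@@]23CC=C(C)[C@@H](OC(=O)CCc2ccccc2)C3)OC1=O | target

## Step count and least certain steps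

Total step count: 22. Longest linear sequence: 21 steps (steps 1 to 19, 21 and 22; step 20 is a one-step side branch).

**Step 5 (key step, proposed new method).** The most likely failure is that conjugate addition at C8, a β-carbon bonded to a quaternary centre on an α-methylated acceptor, is too slow, so that aldol condensation or benzoin coupling of the enolisable aldehyde takes over. Next in likelihood are facial selection at C8 following the substrate instead of the catalyst, and loss of the internal proton transfer, which would erode C7. The fallback leaves the route at 8 and re-enters at 9, by known radical chemistry. Chlorite oxidation of 8 (NaClO2, NaH2PO4, 2-methylbut-2-ene) should give (3S)-3-{8-[(1E)-3-ethoxy-2-methyl-3-oxoprop-1-en-1-yl]-1,4-dioxaspiro[4.5]decan-8-yl}butanoic acid F1. Diphenyl diselenide and tributylphosphine then convert it into the selenoester ethyl (2E)-2-methyl-3-{8-[(2S)-4-oxo-4-(phenylselanyl)butan-2-yl]-1,4-dioxaspiro[4.5]decan-8-yl}prop-2-enoate F2. Slow addition of Bu3SnH with 2,2'-azobis(2-methylpropionitrile) in benzene at 80 °C releases the acyl radical, which closes 5-exo onto C8 to give 9; a radical is far less sensitive than an anion to the neopentyl surroundings. C8 and C7 are then under substrate control only, so the wanted isomer 9 would have to be separated from its epimers.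

**Step 1.** The alkyl-substituted allylic alcohol may ionise too slowly, or only one of its enantiomers may react, so conversion may stall; the acid promoter together with the water released may also open part of the ketal. The fallback goes from 1 to 3 by a sigmatropic route with chirality transfer. Chlorite oxidation of 1 gives 1,4-dioxaspiro[4.5]decane-8-carboxylic acid F3. Esterification with (2R,3E)-pent-3-en-2-ol (N,N'-dicyclohexylcarbodiimide, 4-(dimethylamino)pyridine) gives (2R,3E)-pent-3-en-2-yl 1,4-dioxaspiro[4.5]decane-8-carboxylate F4. Ireland–Claisen rearrangement (LiN(iPr)2, Me3SiCl, THF, −78 °C then 60 °C) gives 8-[(2S,3E)-pent-3-en-2-yl]-1,4-dioxaspiro[4.5]decane-8-carboxylic acid F5; the ketene acetal is symmetric, so the chair with the carbinol methyl equatorial alone relays the carbinol centre into C11. LiAlH4 gives {8-[(2S,3E)-pent-3-en-2-yl]-1,4-dioxaspiro[4.5]decan-8-yl}methanol F6, and Dess–Martin oxidation gives 8-[(2S,3E)-pent-3-en-2-yl]-1,4-dioxaspiro[4.5]decane-8-carbaldehyde F7. Ethenolysis (ethylene, second-generation Hoveyda–Grubbs catalyst) trims the propenyl group to the vinyl group of 3.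

**Step 11.** The discrimination between the two ring arms rests on a conformational preference of the spiro ketone and on the match with the amide, and may be insufficient. The fallback goes from 15 to 18 and replaces selectivity by separation and recycling. Deprotonation of 15 with the achiral hindered lithium 2,2,6,6-tetramethylpiperidide and direct trapping with PhNTf2 gives 18 together with its arm isomer, (1R,4S,5S)-1-[(2S)-1-{[tert-butyl(diphenyl)silyl]oxy}propan-2-yl]-4-methylspiro[4.5]dec-7-en-8-yl trifluoromethanesulfonate F8. The two are diastereomers and are separated by chromatography; the unwanted one is returned to 15 by S–O cleavage with NaOH in aqueous methanol at room temperature and put through again.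

**Step 14.** Competing oxidation of the allylic methyl group, over-oxidation and incomplete conversion are the usual limits of this reagent. The fallback goes from 16 to 20 and places the C16 oxygen by enolate chemistry. Saegusa oxidation of 16 (Pd(OAc)2, MeCN) gives (1R,4S,5S)-1-[(2S)-1-{[tert-butyl(diphenyl)silyl]oxy}propan-2-yl]-4-methylspiro[4.5]dec-6-en-8-one F9, whose only enolisable position is C16. LiN(iPr)2 and Et3SiCl give the dienol ether {[(1R,4S,5S)-1-[(2S)-1-{[tert-butyl(diphenyl)silyl]oxy}propan-2-yl]-4-methylspiro[4.5]deca-6,8-dien-8-yl]oxy}(triethyl)silane F10. Rubottom oxidation with 3-chloroperbenzoic acid gives (1R,4S,5S,9RS)-1-[(2S)-1-{[tert-butyl(diphenyl)silyl]oxy}propan-2-yl]-4-methyl-9-[(triethylsilyl)oxy]spiro[4.5]dec-6-en-8-one F11. Conjugate reduction with LiBH(s-Bu)3 and trapping of the C14=C15 enolate with PhNTf2 give (1R,4S,5S,9RS)-1-[(2S)-1-{[tert-butyl(diphenyl)silyl]oxy}propan-2-yl]-4-methyl-9-[(triethylsilyl)oxy]spiro[4.5]dec-7-en-8-yl trifluoromethanesulfonate F12. Iron-catalysed methylation as in step 13 gives tert-butyl{(2S)-2-[(1R,4S,5S,7RS)-4,8-dimethyl-7-[(triethylsilyl)oxy]spiro[4.5]dec-8-en-1-yl]propoxy}diphenylsilane F13. Mild acidic methanolysis of the triethylsilyl ether, which leaves the tert-butyldiphenylsilyl ether, gives 20.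

**Step 16.** Reagent control may be overridden by the substrate: the C11 methyl shields the face from which hydride has to come, so the pairing may be mismatched. The fallback goes from 21 to 23. Luche reduction of 21 (NaBH4, CeCl3·7H2O, MeOH, −78 °C) under substrate control should give mainly (1R,4S,5S,7R)-1-[(2S)-1-{[tert-butyl(diphenyl)silyl]oxy}propan-2-yl]-4,8-dimethylspiro[4.5]dec-8-en-7-ol F14. Mitsunobu esterification with 3-phenylpropanoic acid (PPh3, diisopropyl azodicarboxylate) converts it into 23 with inversion at C16; any 22 formed alongside is acylated as in step 17.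

**Step 22.** The elimination may give part of the (E) isomer, or base may deprotonate C7 through the extended furanolate and so epimerise it or move the alkene. The fallback goes from 25 to 30 and fixes the geometry by an anti addition. Colvin homologation of 25 with lithiated trimethylsilyldiazomethane (THF, −78 °C) gives the terminal alkyne (1R,4S,5S,7S)-1-[(2S)-but-3-yn-2-yl]-4,8-dimethylspiro[4.5]dec-8-en-7-yl 3-phenylpropanoate F15. Coupling with (Z)-3-iodo-2-methylprop-2-enoic acid (Pd(PPh3)4, CuI, Et3N, MeCN) is followed in the same flask by 5-exo-dig attack of the carboxylate on the alkyne, and anti addition across the triple bond gives the (Z) alkene of 30.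

## Further compounds

F1 | step 5 | (3S)-3-{8-[(1E)-3-ethoxy-2-methyl-3-oxoprop-1-en-1-yl]-1,4-dioxaspiro[4.5]decan-8-yl}butanoic acid | CCOC(=O)/C(C)=C/C1(CCC2(CC1)OCCO2)[C@@H](C)CC(=O)O
F2 | step 5 | ethyl (2E)-2-methyl-3-{8-[(2S)-4-oxo-4-(phenylselanyl)butan-2-yl]-1,4-dioxaspiro[4.5]decan-8-yl}prop-2-enoate | CCOC(=O)/C(C)=C/C1(CCC2(CC1)OCCO2)[C@@H](C)CC(=O)[Se]c1ccccc1
F3 | step 1 | 1,4-dioxaspiro[4.5]decane-8-carboxylic acid | OC(=O)C1CCC2(CC1)OCCO2
F4 | step 1 | (2R,3E)-pent-3-en-2-yl 1,4-dioxaspiro[4.5]decane-8-carboxylate | C/C=C/[C@@H](C)OC(=O)C1CCC2(CC1)OCCO2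
F5 | step 1 | 8-[(2S,3E)-pent-3-en-2-yl]-1,4-dioxaspiro[4.5]decane-8-carboxylic acid | C/C=C/[C@H](C)C1(C(=O)O)CCC2(CC1)OCCO2
F6 | step 1 | {8-[(2S,3E)-pent-3-en-2-yl]-1,4-dioxaspiro[4.5]decan-8-yl}methanol | C/C=C/[C@H](C)C1(CO)CCC2(CC1)OCCO2
F7 | step 1 | 8-[(2S,3E)-pent-3-en-2-yl]-1,4-dioxaspiro[4.5]decane-8-carbaldehyde | C/C=C/[C@H](C)C1(C=O)CCC2(CC1)OCCO2
F8 | step 11 | (1R,4S,5S)-1-[(2S)-1-{[tert-butyl(diphenyl)silyl]oxy}propan-2-yl]-4-methylspiro[4.5]dec-7-en-8-yl trifluoromethanesulfonate | CC(C)(C)[Si](c1ccccc1)(c1ccccc1)OC[C@@H](C)[C@H]1CC[C@H](C)[C@]12CC=C(OS(=O)(=O)C(F)(F)F)CC2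
F9 | step 14 | (1R,4S,5S)-1-[(2S)-1-{[tert-butyl(diphenyl)silyl]oxy}propan-2-yl]-4-methylspiro[4.5]dec-6-en-8-one | CC(C)(C)[Si](c1ccccc1)(c1ccccc1)OC[C@@H](C)[C@H]1CC[C@H](C)[C@@]12C=CC(=O)CC2
F10 | step 14 | {[(1R,4S,5S)-1-[(2S)-1-{[tert-butyl(diphenyl)silyl]oxy}propan-2-yl]-4-methylspiro[4.5]deca-6,8-dien-8-yl]oxy}(triethyl)silane | CC(C)(C)[Si](c1ccccc1)(c1ccccc1)OC[C@@H](C)[C@H]1CC[C@H](C)[C@@]12C=CC(O[Si](CC)(CC)CC)=CC2
F11 | step 14 | (1R,4S,5S,9RS)-1-[(2S)-1-{[tert-butyl(diphenyl)silyl]oxy}propan-2-yl]-4-methyl-9-[(triethylsilyl)oxy]spiro[4.5]dec-6-en-8-one | CC(C)(C)[Si](c1ccccc1)(c1ccccc1)OC[C@@H](C)[C@H]1CC[C@H](C)[C@@]12C=CC(=O)C(O[Si](CC)(CC)CC)C2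
F12 | step 14 | (1R,4S,5S,9RS)-1-[(2S)-1-{[tert-butyl(diphenyl)silyl]oxy}propan-2-yl]-4-methyl-9-[(triethylsilyl)oxy]spiro[4.5]dec-7-en-8-yl trifluoromethanesulfonate | CC(C)(C)[Si](c1ccccc1)(c1ccccc1)OC[C@@H](C)[C@H]1CC[C@H](C)[C@@]12CC=C(OS(=O)(=O)C(F)(F)F)C(O[Si](CC)(CC)CC)C2
F13 | step 14 | tert-butyl{(2S)-2-[(1R,4S,5S,7RS)-4,8-dimethyl-7-[(triethylsilyl)oxy]spiro[4.5]dec-8-en-1-yl]propoxy}diphenylsilane | CC(C)(C)[Si](c1ccccc1)(c1ccccc1)OC[C@@H](C)[C@H]1CC[C@H](C)[C@@]12CC=C(C)C(O[Si](CC)(CC)CC)C2
F14 | step 16 | (1R,4S,5S,7R)-1-[(2S)-1-{[tert-butyl(diphenyl)silyl]oxy}propan-2-yl]-4,8-dimethylspiro[4.5]dec-8-en-7-ol | CC(C)(C)[Si](c1ccccc1)(c1ccccc1)OC[C@@H](C)[C@H]1CC[C@H](C)[C@@]12CC=C(C)[C@H](O)C2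
F15 | step 22 | (1R,4S,5S,7S)-1-[(2S)-but-3-yn-2-yl]-4,8-dimethylspiro[4.5]dec-8-en-7-yl 3-phenylpropanoate | C#C[C@@H](C)[C@H]1CC[C@H](C)[C@@]12CC=C(C)[C@@H](OC(=O)CCc3ccccc3)C2
A1 | alternative 1 | tert-butyl(dimethyl){(2S)-2-[(1R,3S)-3-methyl-2-{(2E)-3-methyl-2-[(trimethylsilyl)oxy]penta-2,4-dien-1-ylidene}cyclopentyl]propoxy}silane | CC(C)(C)[Si](C)(C)OC[C@@H](C)[C@H]1CC[C@H](C)C1=C/C(O[Si](C)(C)C)=C(C)\C=C
A2 | alternative 1 | tert-butyl{(2S)-2-[(1R,4S,5S)-4,8-dimethyl-7-[(trimethylsilyl)oxy]spiro[4.5]deca-6,8-dien-1-yl]propoxy}dimethylsilane | CC(C)(C)[Si](C)(C)OC[C@@H](C)[C@H]2CC[C@H](C)[C@@]23CC=C(C)C(O[Si](C)(C)C)=C3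
A3 | alternative 2 | 3-[(2S,3R)-1-{[tert-butyl(dimethyl)silyl]oxy}-2-methylhept-6-en-3-yl]cyclohex-2-en-1-one | CC(C)(C)[Si](C)(C)OC[C@@H](C)[C@@H](CCC=C)C1=CC(=O)CCC1
A4 | alternative 2 | 2-[(2S)-1-{[tert-butyl(dimethyl)silyl]oxy}propan-2-yl]tricyclo[5.4.0.0(1,5)]undecan-8-one (ring configuration as in the SMILES) | CC(C)(C)[Si](C)(C)OC[C@@H](C)[C@H]2CC[C@@H]3C[C@H]4C(=O)CCC[C@@]234
A5 | alternative 3 | 3-{(2R)-2-[(2S)-1-{[tert-butyl(dimethyl)silyl]oxy}propan-2-yl]-1-hydroxycyclobutyl}cyclohex-2-en-1-one | CC(C)(C)[Si](C)(C)OC[C@@H](C)[C@H]1CCC1(O)C1=CC(=O)CCC1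
A6 | alternative 3 | (4R,5R)-4-[(2S)-1-{[tert-butyl(dimethyl)silyl]oxy}propan-2-yl]spiro[4.5]decane-1,7-dione | CC(C)(C)[Si](C)(C)OC[C@@H](C)[C@H]2CCC(=O)[C@@]23CCCC(=O)C3
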